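**Plan**

1. Retrosynthetic cuts: the C1′ acid comes from its methyl ester and the C5–OH from enolate oxidation. Then O1–C2 is cut together with C3–C3a, which splits the target into cyclohexane-1,3-dione (ring A) and a C15 cis-2,3-epoxy aldehyde. The epoxide comes from Sharpless epoxidation of a (Z)-allylic alcohol; the chain comes from a Wittig reaction (C2′=C3′) and a Johnson–Claisen rearrangement (C6′=C7′) on a C7 aldehyde cut out of nerol.
2. Enabling feature: ring A is a cyclohexane-1,3-dione frozen as its enol ether (O1–C7a=C3a–C4=O). O1 is therefore an enol oxygen, C3a the carbon between two carbonyls, C3 an aldehyde carbon in disguise, and the vicinal O1–C2/HO–C10′ pair an opened epoxide.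
3. Forward order: chain (steps 1–7), epoxide (8), aldehyde (9), then ring B is closed onto ring A in the same operation that joins the two fragments (10), C5 hydroxylation (11), ester cleavage (12).
4. Stereochemistry: C2 and C10′ both come from the Sharpless epoxide (C2 by inversion, C10′ by retention in step 10). The Z olefin of nerol becomes the cis epoxide and so fixes their relative configuration. 6′E comes from the chair Claisen transition state, 2′E from the stabilised ylide, and C5 from a chiral N-sulfonyloxaziridine.
5. Locants: the bicycle is numbered as 1-benzofuran (O1, C2, C3, C3a, C4–C7, C7a); the side chain is numbered as the undecadienoic acid with primes (C1′ = CO2H … C10′ = carbinol carbon).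

Key step: step 10

Remark: the acid is carried as its methyl ester to the last step, and the sense of induction of the oxaziridine in step 11 is not assigned in advance, so it should be determined on small scale (both antipodes of the reagent are equally available).

**Route**

Step 1
Reactants: 1 nerol
Product: 2 tert-butyl{[(2Z)-3,7-dimethylocta-2,6-dien-1-yl]oxy}diphenylsilane
Conditions: t-BuPh2SiCl, imidazole, CH2Cl2, 0 °C to rt
Reagents that add atoms: tert-butyl(chloro)diphenylsilane, CC(C)(C)[Si](Cl)(c1ccccc1)c1ccccc1
Why: Silylation of the primary allylic alcohol gives a bulky, acid-stable ether that should survive the oxidative cleavage, the Grignard addition, the hot orthoester Claisen and the hydride reduction, and that deactivates the 2,3-olefin towards peracid.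

Step 2
Reactants: 2 neryl silyl ether
Product: 4 (4Z)-6-[(tert-butyldiphenylsilyl)oxy]-4-methylhex-4-enal, via terminal epoxide 3 (not isolated)
Conditions: mCPBA (1.05 equiv), NaHCO3, CH2Cl2, −20 to 0 °C; then H5IO6, THF/H2O, 0 °C
Reagents that add atoms: meta-chloroperoxybenzoic acid, OOC(=O)c1cccc(Cl)c1
Why: Peracid epoxidation should pick the electron-rich, unhindered terminal olefin over the one carrying the allylic silyloxy group, and periodic acid then cleaves the epoxide to the aldehyde and acetone without touching the Z olefin.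

Step 3
Reactants: 4 silyloxy aldehyde; 5 isopropenylmagnesium bromide
Product: 6 (6Z)-8-[(tert-butyldiphenylsilyl)oxy]-2,6-dimethylocta-1,6-dien-3-ol (racemic)
Conditions: CH2=C(CH3)MgBr, THF, −78 to 0 °C; then H2O
Reagents that add atoms: none
Why: Grignard 1,2-addition to the only electrophile present gives the secondary allylic alcohol needed for the Claisen step; its carbinol centre is destroyed in step 4, so no stereocontrol is needed.

Step 4
Reactants: 6 allylic alcohol; 7 triethyl orthoacetate
Product: 9 ethyl (4E,8Z)-10-[(tert-butyldiphenylsilyl)oxy]-4,8-dimethyldeca-4,8-dienoate, via ketene acetal 8 (not isolated)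
Conditions: CH3C(OEt)3 (excess), EtCO2H (cat.), 140 °C, EtOH distilled off
Reagents that add atoms: none
Why: The Johnson–Claisen rearrangement passes through a chair transition state with the carbinol substituent equatorial, which should give the trisubstituted C6′=C7′ olefin as the E isomer and add two chain carbons.

Step 5
Reactants: 9 ethyl ester
Product: 10 (4E,8Z)-10-[(tert-butyldiphenylsilyl)oxy]-4,8-dimethyldeca-4,8-dienal
Conditions: i-Bu2AlH (1.1 equiv), CH2Cl2, −78 °C; then aq. potassium sodium tartrate
Reagents that add atoms: none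
Why: Partial reduction of an unhindered ethyl ester at low temperature stops at the aluminium hemiacetal, which gives the aldehyde on work-up; the silyl ether and both olefins are inert.

Step 6
Reactants: 10 aldehyde; 11 methyl 2-(triphenylphosphoranylidene)propanoate
Product: 12 methyl (2E,6E,10Z)-12-[(tert-butyldiphenylsilyl)oxy]-2,6,10-trimethyldodeca-2,6,10-trienoate
Conditions: toluene, 80 °C
Reagents that add atoms: none
Why: Wittig olefination with a stabilised α-methyl ylide should give the (E)-2-methyl enoate under thermodynamic control of oxaphosphetane formation.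

Step 7
Reactants: 12 silyl ether
Product: 13 methyl (2E,6E,10Z)-12-hydroxy-2,6,10-trimethyldodeca-2,6,10-trienoate
Conditions: Bu4NF, AcOH, THF, 0 °C to rt
Reagents that add atoms: none
Why: Buffered fluoride desilylation frees the (Z)-allylic alcohol without hydrolysing the methyl ester or isomerising the olefins.

Step 8
Reactants: 13 (Z)-allylic alcohol
Product: 14 methyl (2E,6E)-9-[(2S,3R)-3-(hydroxymethyl)-2-methyloxiran-2-yl]-2,6-dimethylnona-2,6-dienoate
Conditions: Ti(OiPr)4 (10 mol %), D-(−)-diethyl tartrate (12 mol %), t-BuOOH (anhydrous, in decane), 4 Å molecular sieves, CH2Cl2, −20 °C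
Reagents that add atoms: tert-butyl hydroperoxide, CC(C)(C)OO
Why: Sharpless asymmetric epoxidation acts only on the olefin that carries the allylic hydroxyl, and the titanium D-(−)-tartrate catalyst sets both epoxide centres by reagent control, giving the cis epoxide that is the enantiomer of the one nerol itself gives with the L-(+)-ester.

Step 9
Reactants: 14 epoxy alcohol
Product: 15 methyl (2E,6E)-9-[(2S,3S)-3-formyl-2-methyloxiran-2-yl]-2,6-dimethylnona-2,6-dienoate
Conditions: TEMPO (10 mol %), PhI(OAc)2 (1.1 equiv), CH2Cl2, rt; used crude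
Reagents that add atoms: none
Why: Oxoammonium oxidation of the primary alcohol is neutral and should leave the acid- and base-sensitive epoxy aldehyde, the olefins and the ester intact, with the epoxide carbons unchanged (the descriptor at the CH carbon changes only by priority).

Step 10
Reactants: 15 epoxy aldehyde; 16 cyclohexane-1,3-dione
Product: 19 methyl (2E,6E,10S)-10-hydroxy-2,6-dimethyl-10-[(2S)-4-oxo-2,3,4,5,6,7-hexahydro-1-benzofuran-2-yl]undeca-2,6-dienoate, via alkylidene dione 17 (not isolated), via epoxy dione 18 (not isolated)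
Conditions: L-proline (10 mol %), diethyl 2,6-dimethyl-1,4-dihydropyridine-3,5-dicarboxylate (Hantzsch ester, 1.05 equiv), CH2Cl2, rt; then DBU (1.2 equiv), rt to 40 °C
Reagents that add atoms: none
Why: Proposed new method: the dione condenses with the epoxy aldehyde (proline iminium, Knoevenagel) to the 2-alkylidene dione 17, whose doubly activated C=C takes a hydride from the Hantzsch ester at the former aldehyde carbon to give the 2-(2,3-epoxyalkyl) dione 18, and DBU then ionises the acidic enol so that the enolate oxygen opens the epoxide at its secondary carbon from the back side. The closest known reaction types are the organocatalytic three-component reductive alkylation of cyclic 1,3-diones with aldehydes and a Hantzsch ester, and the base-mediated cyclisation of 2-(2,3-epoxyalkyl)-1,3-diones and ortho-(epoxyalkyl)phenols to 2-(1-hydroxyalkyl)dihydrofurans; new here are an α,β-epoxy aldehyde as the aldehyde partner and the telescoping of the two events. The one ring formed, ring B (O1–C2–C3–C3a–C7a), closes in the 5-exo-tet mode. C2 is set by stereospecific SN2 inversion at the epoxide CH carbon and C10′ keeps the configuration of the quaternary epoxide carbon, so the (2S,3S)-cis-epoxy aldehyde should give the (2S,10′S) product. The step needs O- over C-attack (C-attack would build a strained spiro-cyclopropane and is disfavoured for a stabilised dione enolate), 5-exo over 6-endo opening (secured by closing on the enolate under basic conditions, where attack goes to the less substituted epoxide carbon, whereas acid would favour the tertiary carbon), and hydride transfer to the alkylidene dione only (the isolated olefins, the enoate and the epoxide are not acceptors for a dihydropyridine).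

Step 11
Reactants: 19 bicyclic vinylogous ester
Product: 21 methyl (2E,6E,10S)-10-hydroxy-10-[(2S,5R)-5-hydroxy-4-oxo-2,3,4,5,6,7-hexahydro-1-benzofuran-2-yl]-2,6-dimethylundeca-2,6-dienoate, via disodium dienolate 20 (not isolated)
Conditions: NaN(SiMe3)2 (2.3 equiv), THF, −78 °C; then (10-camphorsulfonyl)oxaziridine (1.3 equiv, enantiomer chosen for the 5R configuration), −78 °C; then AcOH
Reagents that add atoms: (10-camphorsulfonyl)oxaziridine (stereochemistry not shown), CC1(C)C2CCC13CS(=O)(=O)N4OC34C2
Why: After the tertiary hydroxyl, the base removes the kinetic α′ proton at C5 of the vinylogous ester, and the cross-conjugated dienolate is hydroxylated at carbon by the N-sulfonyloxaziridine (enolate α-hydroxylation), with C5 set by reagent control from the camphor skeleton and with no reaction at the isolated olefins or the enoate.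

Step 12
Reactants: 21 methyl ester
Product: 22 (2E,6E,10S)-10-hydroxy-10-[(2S,5R)-5-hydroxy-4-oxo-2,3,4,5,6,7-hexahydro-1-benzofuran-2-yl]-2,6-dimethylundeca-2,6-dienoic acid
Conditions: Me3SnOH (6 equiv), 1,2-dichloroethane, 70 °C; then cold 0.1 M aq. HCl wash
Reagents that add atoms: trimethyltin hydroxide, C[Sn](C)(C)O
Why: Tin hydroxide-mediated ester cleavage is close to neutral and should free the acid without epimerising the α-ketol at C5 or opening the vinylogous ester, both of which aqueous hydroxide would endanger.

**Compound list**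

1 | nerol, (2Z)-3,7-dimethylocta-2,6-dien-1-ol | CC(C)=CCC/C(C)=C\CO | starting material
2 | tert-butyl{[(2Z)-3,7-dimethylocta-2,6-dien-1-yl]oxy}diphenylsilane | CC(C)=CCC/C(C)=C\CO[Si](c1ccccc1)(c1ccccc1)C(C)(C)C | intermediate
3 | tert-butyl{[(2Z)-5-(3,3-dimethyloxiran-2-yl)-3-methylpent-2-en-1-yl]oxy}diphenylsilane (racemic) | CC1(C)OC1CC/C(C)=C\CO[Si](c1ccccc1)(c1ccccc1)C(C)(C)C | intermediate
4 | (4Z)-6-[(tert-butyldiphenylsilyl)oxy]-4-methylhex-4-enal | O=CCC/C(C)=C\CO[Si](c1ccccc1)(c1ccccc1)C(C)(C)C | intermediate
5 | isopropenylmagnesium bromide | CC(=C)[Mg]Br | starting material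
6 | (6Z)-8-[(tert-butyldiphenylsilyl)oxy]-2,6-dimethylocta-1,6-dien-3-ol (racemic) | C=C(C)C(O)CC/C(C)=C\CO[Si](c1ccccc1)(c1ccccc1)C(C)(C)C | intermediate
7 | triethyl orthoacetate | CCOC(C)(OCC)OCC | starting material
8 | tert-butyl({(2Z)-6-[(1-ethoxyethenyl)oxy]-3,7-dimethylocta-2,7-dien-1-yl}oxy)diphenylsilane (racemic ketene acetal) | C=C(OCC)OC(CC/C(C)=C\CO[Si](c1ccccc1)(c1ccccc1)C(C)(C)C)C(C)=C | intermediate
9 | ethyl (4E,8Z)-10-[(tert-butyldiphenylsilyl)oxy]-4,8-dimethyldeca-4,8-dienoate | CCOC(=O)CC/C(C)=C/CC/C(C)=C\CO[Si](c1ccccc1)(c1ccccc1)C(C)(C)C | intermediate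
10 | (4E,8Z)-10-[(tert-butyldiphenylsilyl)oxy]-4,8-dimethyldeca-4,8-dienal | O=CCC/C(C)=C/CC/C(C)=C\CO[Si](c1ccccc1)(c1ccccc1)C(C)(C)C | intermediate
11 | methyl 2-(triphenylphosphoranylidene)propanoate | COC(=O)C(C)=P(c1ccccc1)(c1ccccc1)c1ccccc1 | starting material
12 | methyl (2E,6E,10Z)-12-[(tert-butyldiphenylsilyl)oxy]-2,6,10-trimethyldodeca-2,6,10-trienoate | COC(=O)/C(C)=C/CC/C(C)=C/CC/C(C)=C\CO[Si](c1ccccc1)(c1ccccc1)C(C)(C)C | intermediate
13 | methyl (2E,6E,10Z)-12-hydroxy-2,6,10-trimethyldodeca-2,6,10-trienoate | COC(=O)/C(C)=C/CC/C(C)=C/CC/C(C)=C\CO | intermediate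
14 | methyl (2E,6E)-9-[(2S,3R)-3-(hydroxymethyl)-2-methyloxiran-2-yl]-2,6-dimethylnona-2,6-dienoate | COC(=O)/C(C)=C/CC/C(C)=C/CC[C@]1(C)O[C@@H]1CO | intermediate
15 | methyl (2E,6E)-9-[(2S,3S)-3-formyl-2-methyloxiran-2-yl]-2,6-dimethylnona-2,6-dienoate | COC(=O)/C(C)=C/CC/C(C)=C/CC[C@]1(C)O[C@@H]1C=O | intermediate
16 | cyclohexane-1,3-dione | O=C1CCCC(=O)C1 | starting material
17 | methyl (2E,6E)-9-{(2S,3R)-3-[(2,6-dioxocyclohexylidene)methyl]-2-methyloxiran-2-yl}-2,6-dimethylnona-2,6-dienoate | COC(=O)/C(C)=C/CC/C(C)=C/CC[C@]1(C)O[C@@H]1C=C2C(=O)CCCC2=O | intermediate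
18 | methyl (2E,6E)-9-{(2S,3R)-3-[(2,6-dioxocyclohexyl)methyl]-2-methyloxiran-2-yl}-2,6-dimethylnona-2,6-dienoate | COC(=O)/C(C)=C/CC/C(C)=C/CC[C@]1(C)O[C@@H]1CC2C(=O)CCCC2=O | intermediate
19 | methyl (2E,6E,10S)-10-hydroxy-2,6-dimethyl-10-[(2S)-4-oxo-2,3,4,5,6,7-hexahydro-1-benzofuran-2-yl]undeca-2,6-dienoate | C/C(=C\CC[C@](C)(O)[C@@H]1CC2=C(CCCC2=O)O1)CC/C=C(\C)C(=O)OC | intermediate
20 | disodium salt of 19 (C10′ alkoxide and C4–C5 dienolate) | C/C(=C\CC[C@](C)([O-])[C@@H]1CC2=C(CCC=C2[O-])O1)CC/C=C(\C)C(=O)OC.[Na+].[Na+] | intermediate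
21 | methyl (2E,6E,10S)-10-hydroxy-10-[(2S,5R)-5-hydroxy-4-oxo-2,3,4,5,6,7-hexahydro-1-benzofuran-2-yl]-2,6-dimethylundeca-2,6-dienoate | C/C(=C\CC[C@](C)(O)[C@@H]1CC2=C(CC[C@@H](O)C2=O)O1)CC/C=C(\C)C(=O)OC | intermediate
22 | (2E,6E,10S)-10-hydroxy-10-[(2S,5R)-5-hydroxy-4-oxo-2,3,4,5,6,7-hexahydro-1-benzofuran-2-yl]-2,6-dimethylundeca-2,6-dienoic acid | C/C(=C\CC[C@](C)(O)[C@@H]1CC2=C(CC[C@@H](O)C2=O)O1)CC/C=C(\C)C(=O)O | target

Total step count: 12. Longest linear sequence: 12 steps (nerol 1 to 22).

**Steps most likely to fail**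

1. Step 10 (proposed new method). The epoxy aldehyde may be lost to amine- or acid-induced epoxide opening before it condenses, or the epoxide of 18 may open at its tertiary carbon (6-endo) before the enolate is formed. The fallback uses known reactions, sets out from 14 and returns at 19, and moves the inversion at the epoxide CH carbon to an earlier step. Compound 14 is treated with Cs2CO3 and CO2 in DMF; the carbonate anion formed on the primary hydroxyl opens the epoxide 5-exo at the secondary carbon with inversion and gives the hydroxy carbonate F1. K2CO3 in MeOH at 0 °C releases the triol F2. TEMPO with PhI(OAc)2 oxidises only the primary hydroxyl and gives the dihydroxy aldehyde F3. The standard reductive alkylation with 16, the Hantzsch ester and proline, now without an epoxide in the substrate, passes through the alkylidene dione F4 and gives the dihydroxyalkyl dione F5. Pyridinium p-toluenesulfonate in toluene with molecular sieves then condenses the secondary hydroxyl with the dione carbonyl (cyclodehydration to the vinylogous ester, closing ring B through O1–C7a with the C2–O bond already in place and retained) and gives 19.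

2. Step 11. Facial selectivity of oxygen transfer may be poor for an enolate without an α-substituent, and deprotonation at the γ-position of the enoate may compete. The fallback sets out from 19 and returns at 21, replacing reagent control by an enzymatic separation. The dienolate 20 is oxidised with racemic trans-3-phenyl-2-(phenylsulfonyl)oxaziridine to the C5-epimer mixture F6. A lipase (Burkholderia cepacia lipase, vinyl acetate, t-BuOMe) should acetylate the 5R epimer, as the empirical size rule for secondary alcohols predicts, giving the 5R acetate F7 and leaving the 5S alcohol F8; acetate and alcohol should separate readily on silica. Lipase-catalysed methanolysis of F7 (Candida antarctica lipase B, MeOH) then gives 21 without base.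

3. Step 12. Cleavage of the hindered conjugated ester may be slow, and prolonged heating may cause epimerisation at C5 or opening of the vinylogous ester. The fallback sets out from 19 and returns at 22, reversing the order of the last two steps. Compound 19 is saponified with LiOH in THF/H2O at rt, before the base-sensitive α-ketol exists, to give the acid F9. NaN(SiMe3)2 (3.3 equiv) in THF at −78 °C converts it into the trisodium salt F10, which is oxidised with the same (camphorsulfonyl)oxaziridine (enantiomer again selected for 5R) and gives 22 directly on acidic work-up.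

**Further compounds**

F1 | step 10 | methyl (2E,6E,10S)-10-hydroxy-2,6-dimethyl-10-[(4S)-2-oxo-1,3-dioxolan-4-yl]undeca-2,6-dienoate | C/C(=C\CC[C@](C)(O)[C@@H]1COC(=O)O1)CC/C=C(\C)C(=O)OC
F2 | step 10 | methyl (2E,6E,10S,11S)-10,11,12-trihydroxy-2,6,10-trimethyldodeca-2,6-dienoate | C/C(=C\CC[C@](C)(O)[C@@H](O)CO)CC/C=C(\C)C(=O)OC
F3 | step 10 | methyl (2E,6E,10S,11R)-10,11-dihydroxy-2,6,10-trimethyl-12-oxododeca-2,6-dienoate | C/C(=C\CC[C@](C)(O)[C@@H](O)C=O)CC/C=C(\C)C(=O)OC
F4 | step 10 | methyl (2E,6E,10S,11S)-12-(2,6-dioxocyclohexylidene)-10,11-dihydroxy-2,6,10-trimethyldodeca-2,6-dienoate | C/C(=C\CC[C@](C)(O)[C@@H](O)C=C1C(=O)CCCC1=O)CC/C=C(\C)C(=O)OC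
F5 | step 10 | methyl (2E,6E,10S,11S)-12-(2,6-dioxocyclohexyl)-10,11-dihydroxy-2,6,10-trimethyldodeca-2,6-dienoate | C/C(=C\CC[C@](C)(O)[C@@H](O)CC1C(=O)CCCC1=O)CC/C=C(\C)C(=O)OC
F6 | step 11 | methyl (2E,6E,10S)-10-hydroxy-10-[(2S,5RS)-5-hydroxy-4-oxo-2,3,4,5,6,7-hexahydro-1-benzofuran-2-yl]-2,6-dimethylundeca-2,6-dienoate (C5-epimer mixture) | C/C(=C\CC[C@](C)(O)[C@@H]1CC2=C(CCC(O)C2=O)O1)CC/C=C(\C)C(=O)OC
F7 | step 11 | methyl (2E,6E,10S)-10-[(2S,5R)-5-(acetyloxy)-4-oxo-2,3,4,5,6,7-hexahydro-1-benzofuran-2-yl]-10-hydroxy-2,6-dimethylundeca-2,6-dienoate | C/C(=C\CC[C@](C)(O)[C@@H]1CC2=C(CC[C@@H](OC(C)=O)C2=O)O1)CC/C=C(\C)C(=O)OC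
F8 | step 11 | methyl (2E,6E,10S)-10-hydroxy-10-[(2S,5S)-5-hydroxy-4-oxo-2,3,4,5,6,7-hexahydro-1-benzofuran-2-yl]-2,6-dimethylundeca-2,6-dienoate | C/C(=C\CC[C@](C)(O)[C@@H]1CC2=C(CC[C@H](O)C2=O)O1)CC/C=C(\C)C(=O)OC
F9 | step 12 | (2E,6E,10S)-10-hydroxy-2,6-dimethyl-10-[(2S)-4-oxo-2,3,4,5,6,7-hexahydro-1-benzofuran-2-yl]undeca-2,6-dienoic acid | C/C(=C\CC[C@](C)(O)[C@@H]1CC2=C(CCCC2=O)O1)CC/C=C(\C)C(=O)O
F10 | step 12 | trisodium salt of F9 (carboxylate, C10′ alkoxide and C4–C5 dienolate) | C/C(=C\CC[C@](C)([O-])[C@@H]1CC2=C(CCC=C2[O-])O1)CC/C=C(\C)C(=O)[O-].[Na+].[Na+].[Na+]
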